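- Face 4 questions with one quantity, the **catalyst clock**: the integral over time of the rate constant of the main step, meaning rate divided by substrate and coupling partner.

- order of the initial rate in [coupling partner], near the charge of the west run, the rate being that where two percent of its substrate are product
- order of the initial rate in [substrate], near the charge of the west run, the rate being that where two percent of its substrate are product (one fixed amount of product, the same in the runs compared)
- the south-east run starts with 0.200 M less of substrate and of coupling partner than the west run, and with no product. Compared where both hold the same amount of substrate, once fifteen percent of what the south-east run was charged with has turned into product, is the south-east run faster, slower or alike (within a tenth)?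
- product in the north-west run at 31 min, as a share of the substrate charged

| flask | substrate | coupling partner | free catalyst | time |
|---|---|---|---|---|
| west | 0.500 M | 0.750 M | 0.0500 M |  |
| south-east | 0.300 M | 0.550 M | 0.0500 M |  |
| north | 0.750 M | 0.750 M | 0.0500 M |  |
| north-west | 1.20 M | 0.750 M | 0.0500 M | 31 min |

- west run (time / min: [product] / M): 1.2: 0.082; 2.0: 0.112; 3.1: 0.140; 4.9: 0.182; 7.8: 0.220; 12: 0.252; 20: 0.299; 31: 0.326
- south-east run (time / min: [product] / M): 1.2: 0.040; 2.0: 0.053; 3.1: 0.083; 4.9: 0.095; 7.8: 0.119; 12: 0.141; 20: 0.161; 31: 0.180
- north run (time / min: [product] / M): 1.2: 0.110; 2.0: 0.155; 3.1: 0.191; 4.9: 0.247; 7.8: 0.307; 12: 0.353; 20: 0.400; 31: 0.432

(readings scatter by 0.004 M)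

- Overall: substrate + coupling partner -> product, with free catalyst as catalyst.
- Constant volume, constant temperature.
- Bound and free are read together.
- "The second partner" is coupling partner.
- An order is taken over about fifteen percent of the charge, up and down.

- Work in fractions of the charge. Where substrate and partner are charged alike, as in the north run, the clock is the fraction turned over the fraction untouched, divided by the charge. For the north run this closed form reads 1.81 /M at 31 min.
- For unequal charges, let E be the exponential of substrate charge less partner charge, times the clock, and a be substrate charge over partner charge. The substrate share turned is then (E less one) over (aE less one).
- Start with the main step by itself, at a constant pace. The first north reading gives 0.191 /M/min, so this step of the reckoning puts the north-west run at 60.8% by 31 min. That is close to the ceiling of 62.5% set by the partner, the limiting reagent there, charged at 0.750 M against 1.20 M of substrate.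
- Now add a dying catalyst. The north clock stands at 1.19 /M by 12 min, so its later pace is 0.0329 /M/min, slower than the first. Put the measured clock in the rule and the north-west share falls to 48.2%.
- Add the rest. The west run, thinner in substrate at the same partner charge, reads a clock of 1.94 /M at 31 min, longer than the north reading. Stretch that trend in substrate charge to the north-west run and the clock is 1.58 /M, which gives 45.9%.
- Commit to a share between 45.9% and 48.2%, and to orders below one.
- Expect the south-east run to be faster at the matched point. It gets there between 1.2 min and 2.0 min, earlier than the west run, which arrives between 7.8 min and 12 min, and the north clock runs at 0.191 /M/min over its first 1.2 min but slower, at 0.0329 /M/min, after 12 min.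
- The forecast gives an order of 1 for the partner and 1 for substrate, calls the south-east run faster, and puts the north-west run at 48.5%, above the range just given, holding that “the catalyst is dying with time”.
- The flask gives 47.4% for the north-west run, with orders 0.92 in substrate and 0.82 in partner, and the south-east run faster by a factor of 2.8 at the matched point.

    free catalyst + substrate + coupling partner → product + free catalyst (7.020 /M²/min)
    substrate + coupling partner ⇌ idle substrate-reagent adduct, settled at all times (0.5330 /M)
    2 free catalyst → 2 spent catalyst (3.006 /M/min)

- Run the rule backwards: that share means a clock of 1.73 /M at 31 min, shorter than the north clock of 1.81 /M and longer than the stretched 1.58 /M.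
- Put the north clock on the south-east run: it turns 55.8% of the substrate charge by 31 min, and that run read 60.0%.

The numbers in the tables are calculated with constants of no real substance, and the scatter is random.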